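The data stem from a simulated flask from invented constants.

The chemist who made the forecast and I read the same two earlier runs and disagreed about what happens to the target once the substrate stalls. The flasks amber, red and ochre now have to be judged.

| setting | spring | summer | amber | red | ochre |
|---|---|---|---|---|---|
| substrate | 0.010 M | 0.040 M | 0.020 M | 0.020 M | 0.020 M |
| temperature | 55 °C | 68 °C |  | 75 °C | 60 °C |
| remark | run made earlier | run made earlier | at 75 °C until 20 min, from then on at 60 °C |  |  |
| time |  |  | 25 min | 25 min | 25 min |

| run | time / min | target / % | substrate / % |
|---|---|---|---|
| spring | 8.00 | 34 | 23 |
| spring | 15.0 | 41 | 12 |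
| spring | 20.0 | 40 | 9 |
| spring | 30.0 | 40 | 11 |
| spring | 40.0 | 40 | 8 |
| spring | 50.0 | 39 | 7 |
| summer | 3.00 | 19 | 15 |
| summer | 6.00 | 13 | 12 |
| summer | 8.00 | 15 | 11 |
| summer | 12.0 | 11 | 10 |
| summer | 15.0 | 13 | 8 |
| summer | 20.0 | 10 | 8 |

(scatter of a reading: 1.5 percentage points)

- the flask that comes out highest in amount of target, in percent of the substrate charged, or "all alike" when all lie within 1.5 percentage points (amber / red / ochre / all alike)
- target at the end, in percent of the substrate charged, amber
- target at the end, in percent of the substrate charged, red
- target at the end, in percent of the substrate charged, ochre

The forecast sees a real loss of target: the target readings of summer fell from 19% to 10%, and for red “the target should decay quickly if the loss is thermally driven”. It gives 28% for ochre, 8% for amber and 6.5% for red, so ochre comes out on top.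

I read the late readings as a balance between target and substrate, thermodynamic control of their ratio in the field's term, and I watch the ratio c(target)/c(substrate). At a given temperature a one-to-one balance does not depend on the charge, so this ratio should separate temperature from concentration. Summing the last 3 readings to soften the scatter, spring reads 4.58 at 55 °C and summer reads 1.31 at 68 °C.

From these I take the span, the heating over which the ratio falls by a factor of 2, which reads 7.19 K. Counting spans, like counting half-lives, gives 2.83 for ochre and 0.666 for red. Taking substrate as 8%, the last summer reading, my target is 22.6% in ochre and 5.33% in red.

We part on amber. The forecast lets the cooler last minutes barely decay the target, so that amber ends slightly above red, while I let the target and substrate present at the change share out again at the ochre ratio, which gives 9.85%. That is my own number, and it differs from the forecast's.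

The flasks give 26.3% for ochre, 10.9% for amber and 4.83% for red, so ochre is highest, and the forecast held. Behind the end value of amber stands a rise: its target climbed from 5.69% to 10.9% after the change, but that climb of 5.2 percentage points is smaller than the gap of 15 points to ochre. The forecast's decay has its own region, a flask left long at one temperature: red goes down to 0.600% by 250 min, with target to substrate then at 0.552.

    substrate ⇌ intermediate (K = 2.00, k = 0.00440 /s, Ea = 92.0 kJ/mol, ΔH = −47.0 kJ/mol)
    intermediate ⇌ target (K = 1.30, k = 0.0380 /s, Ea = 92.0 kJ/mol, ΔH = −53.0 kJ/mol)
    2 substrate → self-condensation product (k = 0.140 /M/s, Ea = 64.0 kJ/mol)
    (constants at 60 °C)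

In ochre the step between intermediate and target, taken by itself and both ways together, relaxes with a half-life of 0.172 min, far shorter than the run's 25 min. At the end of ochre, target stands to intermediate at 1.30, beside an equilibrium constant of that step of 1.30. The end ratios of target to substrate are 2.86 in ochre and 0.574 in red, against my 2.83 and 0.666. A repeat of ochre at 85 °C lies 2.36 spans above summer, which gives a ratio of 0.254. That flask ends with 0.855% target on 4.04% substrate, a ratio of 0.212.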